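**Retrosynthetic overview**

1. Target 28 ← 27 (fluoride desilylation) ← 26 (DIBAL-H on both esters). All hydroxyl groups are unmasked only after the ring system is complete.
2. The dihydrofuran ring of 26 ← the six-membered pyranone ring of 3-diazoflavanone 23, by photochemical Wolff ring contraction. C4a migrates from C4 to C3, C4 leaves the ring as the C3 ester carbon (later C3–CH2OH), and the enol is protonated anti to the C2 aryl group to give the 2,3-cis isomer.
3. Enabling feature: C3 of the dihydrobenzofuran carries exactly one exocyclic carbon and is bonded to arene carbon C3a. That carbon can be written back into the ring between C3 and C3a as the C4 carbonyl of a chroman-4-one, which also activates C3 for diazo transfer.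
4. 23 ← flavanone 21 ← Pd/PyOx asymmetric conjugate addition of arylboronic acid 20 to chromone 6 (sets C2).
5. 20 ← phenol 9 + methyl D-glycerate 7 (Mitsunobu inversion sets C8; Weinreb amide, aryl Grignard and chelation-controlled reduction set C7). 6 ← acetophenone 1. Ring order: pyranone ring (step 2), saturated to the flavanone (step 12), contracted to the dihydrofuran (step 14).

Key step: step 14

Remark: the descriptors of the target correspond to a 2,3-cis dihydrobenzofuran (2R,3R) and an erythro (7R,8S) arylglycerol unit; the route is laid out for exactly this isomer.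

Abbreviation used in names: Ar* = 4-{[(1R,2S)-1-(tert-butyldimethylsilyloxy)-1-[3-methoxy-4-(triisopropylsilyloxy)phenyl]-3-(triisopropylsilyloxy)propan-2-yl]oxy}-3,5-dimethoxyphenyl.

**Route**

Step 1
Reactants: 1 1-(2-hydroxy-3-methoxyphenyl)ethan-1-one
Product: 2 1-(5-bromo-2-hydroxy-3-methoxyphenyl)ethan-1-one
Conditions: NBS (1.05 equiv), MeCN, 0 °C to rt
Reagents that add atoms: N-bromosuccinimide, O=C1CCC(=O)N1Br
Why: Electrophilic aromatic bromination should go to the only free position that is para to the phenol OH and meta to the acetyl group.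

Step 2
Reactants: 2 1-(5-bromo-2-hydroxy-3-methoxyphenyl)ethan-1-one
Product: 4 bromochromone 6-bromo-8-methoxy-4H-chromen-4-one, via enaminone 3 (not isolated)
Conditions: DMF-DMA, toluene, 100 °C; then conc. HCl, CH2Cl2, 40 °C
Reagents that add atoms: N,N-dimethylformamide dimethyl acetal, COC(OC)N(C)C
Why: Enaminone formation from the methyl ketone followed by acid-promoted intramolecular addition of the phenol and loss of dimethylamine is the standard chromone synthesis from 2'-hydroxyacetophenones.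

Step 3
Reactants: 4 bromochromone; 5 (3-ethoxy-3-oxopropyl)zinc bromide
Product: 6 ethyl 3-(8-methoxy-4-oxo-4H-chromen-6-yl)propanoate
Conditions: Pd(OAc)2 (2 mol %), SPhos (4 mol %), THF, 50 °C
Reagents that add atoms: none
Why: Negishi sp2–sp3 coupling needs no base, so the base-sensitive chromone and the ester should survive; the organozinc does not add to the enone without copper.

Step 4
Reactants: 7 methyl (R)-2,3-dihydroxypropanoate (methyl D-glycerate)
Product: 8 methyl (R)-2-hydroxy-3-(triisopropylsilyloxy)propanoate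
Conditions: TIPSCl (1.05 equiv), imidazole, CH2Cl2, 0 °C to rt
Reagents that add atoms: triisopropylsilyl chloride, CC(C)[Si](Cl)(C(C)C)C(C)C
Why: The bulky silyl chloride should silylate the primary hydroxyl selectively over the secondary α-hydroxyl.

Step 5
Reactants: 8 methyl (R)-2-hydroxy-3-(triisopropylsilyloxy)propanoate; 9 4-bromo-2,6-dimethoxyphenol
Product: 10 methyl (S)-2-(4-bromo-2,6-dimethoxyphenoxy)-3-(triisopropylsilyloxy)propanoate
Conditions: PPh3, DIAD, THF, 0 °C to rt
Reagents that add atoms: none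
Why: Mitsunobu etherification of an α-hydroxy ester proceeds by SN2 with clean inversion (R to S), which sets the future C8 stereocentre.

Step 6
Reactants: 10 aryl ether ester
Product: 11 (S)-2-(4-bromo-2,6-dimethoxyphenoxy)-N-methoxy-N-methyl-3-(triisopropylsilyloxy)propanamide
Conditions: MeNH(OMe)·HCl, AlMe3, CH2Cl2, 0 °C to rt
Reagents that add atoms: N,O-dimethylhydroxylamine hydrochloride, CNOC.Cl
Why: Weinreb aminolysis with the aluminium amide is non-basic, so the α-aryloxy stereocentre should not epimerise.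

Step 7
Reactants: 12 4-bromo-2-methoxyphenol
Product: 13 (4-bromo-2-methoxyphenoxy)triisopropylsilane
Conditions: TIPSCl, imidazole, DMF, rt
Reagents that add atoms: triisopropylsilyl chloride, CC(C)[Si](Cl)(C(C)C)C(C)C
Why: Standard phenol silylation; the aryl TIPS ether is chosen because it tolerates the later organometallic and basic steps.

Step 8
Reactants: 11 Weinreb amide; 13 (4-bromo-2-methoxyphenoxy)triisopropylsilane
Product: 15 aryl ketone (S)-2-(4-bromo-2,6-dimethoxyphenoxy)-1-[3-methoxy-4-(triisopropylsilyloxy)phenyl]-3-(triisopropylsilyloxy)propan-1-one, via Grignard reagent 14 (not isolated)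
Conditions: 13, Mg, THF, 50 °C; then 11, THF, 0 °C; aq. NH4Cl
Reagents that add atoms: none
Why: Grignard addition to a Weinreb amide stops at the chelated tetrahedral intermediate, so the ketone is released only on neutral work-up and the α-stereocentre is not exposed to base; an aryl Grignard does not exchange with the aryl bromide of 11.

Step 9
Reactants: 15 aryl ketone
Product: 16 (1R,2S)-2-(4-bromo-2,6-dimethoxyphenoxy)-1-[3-methoxy-4-(triisopropylsilyloxy)phenyl]-3-(triisopropylsilyloxy)propan-1-ol (erythro)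
Conditions: Zn(BH4)2, Et2O, −30 to 0 °C; aq. NH4Cl
Reagents that add atoms: none
Why: Chelation-controlled (Cram-chelate) reduction: zinc bridges the carbonyl and the α-aryloxy oxygen (assisted by an ortho methoxy group), and hydride enters from the side of the α-hydrogen, which should give the anti (erythro) alcohol with C7 = R; the silylated C9 oxygen does not compete as a chelating site.

Step 10
Reactants: 16 erythro alcohol
Product: 17 tert-butyl{(1R,2S)-2-(4-bromo-2,6-dimethoxyphenoxy)-1-[3-methoxy-4-(triisopropylsilyloxy)phenyl]-3-(triisopropylsilyloxy)propoxy}dimethylsilane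
Conditions: TBSOTf, 2,6-lutidine, CH2Cl2, −40 to 0 °C
Reagents that add atoms: tert-butyldimethylsilyl triflate, CC(C)(C)[Si](C)(C)OS(=O)(=O)C(F)(F)F
Why: Silyl triflate with a hindered base silylates the hindered benzylic alcohol without ionising it.

Step 11
Reactants: 17 aryl bromide
Product: 20 arylboronic acid Ar*–B(OH)2, via aryllithium 18 (not isolated), via diisopropyl boronate 19 (not isolated)
Conditions: n-BuLi (1.1 equiv), THF, −78 °C; B(OiPr)3, −78 °C to rt; aq. NH4Cl
Reagents that add atoms: triisopropyl borate, CC(C)OB(OC(C)C)OC(C)C; water, O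
Why: Bromine–lithium exchange, trapping with the borate and hydrolysis is the standard route to arylboronic acids; no electrophilic group is present and silyl ethers tolerate n-BuLi at −78 °C.

Step 12
Reactants: 6 chromone ester; 20 arylboronic acid
Product: 21 flavanone ethyl 3-[(2R)-2-Ar*-8-methoxy-4-oxochroman-6-yl]propanoate
Conditions: Pd(OCOCF3)2 (5 mol %), (S)-t-BuPyOx (6 mol %), NH4PF6 (30 mol %), H2O (5 equiv), ClCH2CH2Cl, 40 °C; 6 in slight excess
Reagents that add atoms: none
Why: Pd(II)/pyridine-oxazoline-catalysed asymmetric conjugate addition of arylboronic acids to chromones: the ligand controls the face of aryl–Pd insertion at C2 and water protonates the Pd enolate; the ligand enantiomer is chosen to give 2R ((S)-t-BuPyOx by analogy with cyclic enones, otherwise its antipode).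

Step 13
Reactants: 21 flavanone
Product: 23 3-diazoflavanone ethyl 3-[(2S)-2-Ar*-3-diazo-8-methoxy-4-oxochroman-6-yl]propanoate (same spatial arrangement at C2 as 21), via trifluoroacetyl ketone 22 (not isolated)
Conditions: LiHMDS (1.1 equiv), THF, −78 °C; CF3CO2CH2CF3, −78 °C; aq. NH4Cl; then MsN3, Et3N, H2O (1 equiv), MeCN, rt
Reagents that add atoms: methanesulfonyl azide, CS(=O)(=O)N=[N+]=[N-]
Why: Detrifluoroacetylative diazo transfer: kinetic enolisation at C3 (the only α-position), C-trifluoroacylation and diazo transfer with loss of the trifluoroacetyl group; the low temperature is meant to keep the enolate from opening the pyranone ring by β-elimination.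

Step 14
Reactants: 23 3-diazoflavanone
Product: 26 cis ester methyl (2R,3S)-2-Ar*-5-(3-ethoxy-3-oxopropyl)-7-methoxy-2,3-dihydro-1-benzofuran-3-carboxylate, via ketene 24 (not isolated), via ester enol 25 (not isolated)
Conditions: hν (405 nm LEDs), degassed MeOH–THF (4:1), −40 °C
Reagents that add atoms: methanol, CO
Why: Direct excitation of the cyclic, s-Z-locked α-diazo ketone expels N2 with a concerted 1,2-shift of arene carbon C4a from C4 to C3 (photochemical Wolff rearrangement, the reaction type that turns 2-diazo-1-indanones and 2-diazo-1-tetralones into benzocyclobutene- and indane-carboxylates), so the six-membered pyranone ring contracts to the five-membered dihydrofuran ring and C4 becomes an exocyclic ketene carbon. The five-membered ring is therefore closed by a 1,2 C-to-C migration and not by a cyclisation; the O1–C2 bond is untouched, so C2 keeps its configuration. Methanol adds to the ketene to give ester enol 25, which should be protonated at C3 from the face opposite the bulky C2 aryl group, placing CO2Me cis to the aryl group (kinetic, contra-thermodynamic control, the same bias that gives the hindered acid in D-ring contractions of 16-diazo-17-keto steroids). The step needs Wolff shift over carbene 1,2-H or 1,2-aryl shifts (to flavone or isoflavone), which the s-Z geometry, metal-free direct irradiation and the electron-rich migrating arene should secure, and kinetic over thermodynamic protonation, which the low temperature and neutral medium should secure.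

Step 15
Reactants: 26 cis ester
Product: 27 diol 3-[(2R,3R)-2-Ar*-3-(hydroxymethyl)-7-methoxy-2,3-dihydro-1-benzofuran-5-yl]propan-1-ol
Conditions: DIBAL-H (7 equiv), CH2Cl2, −78 to −30 °C; Rochelle salt
Reagents that add atoms: none
Why: Excess DIBAL-H reduces both esters to primary alcohols under non-basic, low-temperature conditions, so the epimerisable cis C3 centre should be preserved (the transient aldehyde is reduced at once).

Step 16
Reactants: 27 diol
Product: 28 target (1R,2S)-2-{4-[(2R,3R)-3-(hydroxymethyl)-5-(3-hydroxypropyl)-7-methoxy-2,3-dihydro-1-benzofuran-2-yl]-2,6-dimethoxyphenoxy}-1-(4-hydroxy-3-methoxyphenyl)propane-1,3-diol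
Conditions: TBAF (6 equiv), AcOH (6 equiv), THF, 0 °C to rt
Reagents that add atoms: none
Why: Fluoride cleaves the aryl TIPS, primary TIPS and benzylic TBS ethers in one operation; the acetic acid buffer suppresses quinone methide formation from the freed p-hydroxybenzyl alcohol.

**Compound list**

1 | 1-(2-hydroxy-3-methoxyphenyl)ethan-1-one | CC(=O)c1cccc(OC)c1O | starting material
2 | 1-(5-bromo-2-hydroxy-3-methoxyphenyl)ethan-1-one | CC(=O)c1cc(Br)cc(OC)c1O | intermediate
3 | (E)-1-(5-bromo-2-hydroxy-3-methoxyphenyl)-3-(dimethylamino)prop-2-en-1-one (enaminone) | CN(C)/C=C/C(=O)c1cc(Br)cc(OC)c1O | intermediate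
4 | 6-bromo-8-methoxy-4H-chromen-4-one | COc1cc(Br)cc2c(=O)ccoc12 | intermediate
5 | (3-ethoxy-3-oxopropyl)zinc bromide | CCOC(=O)CC[Zn]Br | starting material
6 | ethyl 3-(8-methoxy-4-oxo-4H-chromen-6-yl)propanoate | CCOC(=O)CCc1cc(OC)c2occc(=O)c2c1 | intermediate
7 | methyl (R)-2,3-dihydroxypropanoate | COC(=O)[C@H](O)CO | starting material
8 | methyl (R)-2-hydroxy-3-(triisopropylsilyloxy)propanoate | COC(=O)[C@H](O)CO[Si](C(C)C)(C(C)C)C(C)C | intermediate
9 | 4-bromo-2,6-dimethoxyphenol | COc1cc(Br)cc(OC)c1O | starting material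
10 | methyl (S)-2-(4-bromo-2,6-dimethoxyphenoxy)-3-(triisopropylsilyloxy)propanoate | COC(=O)[C@@H](Oc1c(OC)cc(Br)cc1OC)CO[Si](C(C)C)(C(C)C)C(C)C | intermediate
11 | (S)-2-(4-bromo-2,6-dimethoxyphenoxy)-N-methoxy-N-methyl-3-(triisopropylsilyloxy)propanamide | CON(C)C(=O)[C@@H](Oc1c(OC)cc(Br)cc1OC)CO[Si](C(C)C)(C(C)C)C(C)C | intermediate
12 | 4-bromo-2-methoxyphenol | COc1cc(Br)ccc1O | starting material
13 | (4-bromo-2-methoxyphenoxy)triisopropylsilane | COc1cc(Br)ccc1O[Si](C(C)C)(C(C)C)C(C)C | intermediate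
14 | [3-methoxy-4-(triisopropylsilyloxy)phenyl]magnesium bromide | COc1cc([Mg]Br)ccc1O[Si](C(C)C)(C(C)C)C(C)C | intermediate
15 | (S)-2-(4-bromo-2,6-dimethoxyphenoxy)-1-[3-methoxy-4-(triisopropylsilyloxy)phenyl]-3-(triisopropylsilyloxy)propan-1-one | COc1cc(C(=O)[C@@H](Oc2c(OC)cc(Br)cc2OC)CO[Si](C(C)C)(C(C)C)C(C)C)ccc1O[Si](C(C)C)(C(C)C)C(C)C | intermediate
16 | (1R,2S)-2-(4-bromo-2,6-dimethoxyphenoxy)-1-[3-methoxy-4-(triisopropylsilyloxy)phenyl]-3-(triisopropylsilyloxy)propan-1-ol | COc1cc([C@@H](O)[C@@H](Oc2c(OC)cc(Br)cc2OC)CO[Si](C(C)C)(C(C)C)C(C)C)ccc1O[Si](C(C)C)(C(C)C)C(C)C | intermediate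
17 | 1-O-TBS ether of 16 (Ar*–Br) | COc1cc([C@@H](O[Si](C)(C)C(C)(C)C)[C@@H](Oc2c(OC)cc(Br)cc2OC)CO[Si](C(C)C)(C(C)C)C(C)C)ccc1O[Si](C(C)C)(C(C)C)C(C)C | intermediate
18 | aryllithium Ar*–Li | COc1cc([C@@H](O[Si](C)(C)C(C)(C)C)[C@@H](Oc2c(OC)cc([Li])cc2OC)CO[Si](C(C)C)(C(C)C)C(C)C)ccc1O[Si](C(C)C)(C(C)C)C(C)C | intermediate
19 | diisopropyl boronate Ar*–B(OiPr)2 | COc1cc([C@@H](O[Si](C)(C)C(C)(C)C)[C@@H](Oc2c(OC)cc(B(OC(C)C)OC(C)C)cc2OC)CO[Si](C(C)C)(C(C)C)C(C)C)ccc1O[Si](C(C)C)(C(C)C)C(C)C | intermediate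
20 | arylboronic acid Ar*–B(OH)2 | COc1cc([C@@H](O[Si](C)(C)C(C)(C)C)[C@@H](Oc2c(OC)cc(B(O)O)cc2OC)CO[Si](C(C)C)(C(C)C)C(C)C)ccc1O[Si](C(C)C)(C(C)C)C(C)C | intermediate
21 | ethyl 3-[(2R)-2-Ar*-8-methoxy-4-oxochroman-6-yl]propanoate | CCOC(=O)CCc1cc(OC)c2O[C@H](CC(=O)c2c1)c1cc(OC)c(O[C@@H](CO[Si](C(C)C)(C(C)C)C(C)C)[C@H](O[Si](C)(C)C(C)(C)C)c2ccc(O[Si](C(C)C)(C(C)C)C(C)C)c(OC)c2)c(OC)c1 | intermediate
22 | 3-(trifluoroacetyl) derivative of 21 (C3 epimers and enol; C2 as in 21) | CCOC(=O)CCc1cc(OC)c2O[C@H](C(C(=O)C(F)(F)F)C(=O)c2c1)c1cc(OC)c(O[C@@H](CO[Si](C(C)C)(C(C)C)C(C)C)[C@H](O[Si](C)(C)C(C)(C)C)c2ccc(O[Si](C(C)C)(C(C)C)C(C)C)c(OC)c2)c(OC)c1 | intermediate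
23 | ethyl 3-[(2S)-2-Ar*-3-diazo-8-methoxy-4-oxochroman-6-yl]propanoate | CCOC(=O)CCc1cc(OC)c2O[C@H](C(=[N+]=[N-])C(=O)c2c1)c1cc(OC)c(O[C@@H](CO[Si](C(C)C)(C(C)C)C(C)C)[C@H](O[Si](C)(C)C(C)(C)C)c2ccc(O[Si](C(C)C)(C(C)C)C(C)C)c(OC)c2)c(OC)c1 | intermediate
24 | ketene: ethyl 3-[2-Ar*-7-methoxy-3-(oxomethylidene)-2,3-dihydro-1-benzofuran-5-yl]propanoate (C2 as in 21) | CCOC(=O)CCc1cc(OC)c2O[C@H](C(=C=O)c2c1)c1cc(OC)c(O[C@@H](CO[Si](C(C)C)(C(C)C)C(C)C)[C@H](O[Si](C)(C)C(C)(C)C)c2ccc(O[Si](C(C)C)(C(C)C)C(C)C)c(OC)c2)c(OC)c1 | intermediate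
25 | ester enol: 3-[hydroxy(methoxy)methylidene] analogue of 24 (C2 as in 21) | CCOC(=O)CCc1cc(OC)c2O[C@H](C(=C(O)OC)c2c1)c1cc(OC)c(O[C@@H](CO[Si](C(C)C)(C(C)C)C(C)C)[C@H](O[Si](C)(C)C(C)(C)C)c2ccc(O[Si](C(C)C)(C(C)C)C(C)C)c(OC)c2)c(OC)c1 | intermediate
26 | methyl (2R,3S)-2-Ar*-5-(3-ethoxy-3-oxopropyl)-7-methoxy-2,3-dihydro-1-benzofuran-3-carboxylate (2,3-cis) | CCOC(=O)CCc1cc(OC)c2O[C@H]([C@@H](C(=O)OC)c2c1)c1cc(OC)c(O[C@@H](CO[Si](C(C)C)(C(C)C)C(C)C)[C@H](O[Si](C)(C)C(C)(C)C)c2ccc(O[Si](C(C)C)(C(C)C)C(C)C)c(OC)c2)c(OC)c1 | intermediate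
27 | 3-[(2R,3R)-2-Ar*-3-(hydroxymethyl)-7-methoxy-2,3-dihydro-1-benzofuran-5-yl]propan-1-ol (2,3-cis) | OCCCc1cc(OC)c2O[C@H]([C@@H](CO)c2c1)c1cc(OC)c(O[C@@H](CO[Si](C(C)C)(C(C)C)C(C)C)[C@H](O[Si](C)(C)C(C)(C)C)c2ccc(O[Si](C(C)C)(C(C)C)C(C)C)c(OC)c2)c(OC)c1 | intermediate
28 | (1R,2S)-2-{4-[(2R,3R)-3-(hydroxymethyl)-5-(3-hydroxypropyl)-7-methoxy-2,3-dihydro-1-benzofuran-2-yl]-2,6-dimethoxyphenoxy}-1-(4-hydroxy-3-methoxyphenyl)propane-1,3-diol | OCCCc1cc(OC)c2O[C@H]([C@@H](CO)c2c1)c1cc(OC)c(O[C@@H](CO)[C@H](O)c2ccc(O)c(OC)c2)c(OC)c1 | target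

**Step count**

Total: 16 steps. Longest linear sequence: 12 steps (7 → 8 → 10 → 11 → 15 → 16 → 17 → 20 → 21 → 23 → 26 → 27 → 28).

**Steps most likely to fail, with fallbacks**

Step 14. The risk is poor facial selectivity in the protonation of ester enol 25 (or later epimerisation), so that the C3 epimer forms alongside or instead of 26. The fallback sets out from 23 and comes back at 26. The photolysis is run as planned and the C3-epimeric product, the trans ester methyl (2R,3R)-2-Ar*-5-(3-ethoxy-3-oxopropyl)-7-methoxy-2,3-dihydro-1-benzofuran-3-carboxylate F1, is not discarded. F1 (or the ester mixture) is converted into a single lithium ester enolate with LiHMDS in THF at −78 °C and added quickly to a cold solution of a hindered proton donor (2,6-di-tert-butyl-4-methylphenol, THF, −90 °C). Kinetic protonation of the exocyclic enolate from the face away from the C2 aryl group, a classical way to reach the less stable cis isomer, should give 26. The short contact time at low temperature is meant to keep β-elimination of the ring oxygen slow.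

Step 13. The risk is E1cB opening of the lithium enolate of the flavanone to the 2'-hydroxychalcone before C-acylation, which would erase the C2 configuration. The fallback sets out from 21 and comes back at 23, and activates C3 from the acid side. Nitrosation with tert-butyl nitrite and TMSCl in CH2Cl2 at −20 °C (the classical acid-mediated α-oximation of flavanones) should give the α-oximino ketone ethyl 3-[(2S)-2-Ar*-3-(hydroxyimino)-8-methoxy-4-oxochroman-6-yl]propanoate F2. In F2, C3 is sp2 and can no longer trigger ring opening. Forster reaction of F2 with chloramine (generated from NaOCl and aqueous NH3, THF, 0 °C) should then give diazo ketone 23.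

Step 12. The risk is protodeboronation of the electron-rich boronic acid outrunning a slow ligand-controlled insertion, or insufficient facial control by the chiral catalyst. The fallback sets out from 6 and 20 and comes back at 21, and replaces enantioselective C–C bond formation by a resolution. The addition is run with an achiral, more active cationic Pd(II)/2,2'-bipyridine catalyst, which should give 21 together with its C2 epimer ethyl 3-[(2S)-2-Ar*-8-methoxy-4-oxochroman-6-yl]propanoate F3. Asymmetric transfer hydrogenation under kinetic resolution conditions then follows (RuCl(p-cymene)(TsDPEN), HCO2H/Et3N, using the catalyst enantiomer that reduces 2S-flavanones faster, to be identified on racemic flavanone). This should convert F3 into the cis-flavan-4-ol ethyl 3-[(2S,4S)-2-Ar*-4-hydroxy-8-methoxychroman-6-yl]propanoate F4 and leave 21, which is separated by chromatography.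

**Further compounds**

F1 | step 14 | methyl (2R,3R)-2-Ar*-5-(3-ethoxy-3-oxopropyl)-7-methoxy-2,3-dihydro-1-benzofuran-3-carboxylate (2,3-trans) | CCOC(=O)CCc1cc(OC)c2O[C@H]([C@H](C(=O)OC)c2c1)c1cc(OC)c(O[C@@H](CO[Si](C(C)C)(C(C)C)C(C)C)[C@H](O[Si](C)(C)C(C)(C)C)c2ccc(O[Si](C(C)C)(C(C)C)C(C)C)c(OC)c2)c(OC)c1
F2 | step 13 | ethyl 3-[(2S)-2-Ar*-3-(hydroxyimino)-8-methoxy-4-oxochroman-6-yl]propanoate (oxime geometry not defined; C2 as in 21) | CCOC(=O)CCc1cc(OC)c2O[C@H](C(=NO)C(=O)c2c1)c1cc(OC)c(O[C@@H](CO[Si](C(C)C)(C(C)C)C(C)C)[C@H](O[Si](C)(C)C(C)(C)C)c2ccc(O[Si](C(C)C)(C(C)C)C(C)C)c(OC)c2)c(OC)c1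
F3 | step 12 | ethyl 3-[(2S)-2-Ar*-8-methoxy-4-oxochroman-6-yl]propanoate | CCOC(=O)CCc1cc(OC)c2O[C@@H](CC(=O)c2c1)c1cc(OC)c(O[C@@H](CO[Si](C(C)C)(C(C)C)C(C)C)[C@H](O[Si](C)(C)C(C)(C)C)c2ccc(O[Si](C(C)C)(C(C)C)C(C)C)c(OC)c2)c(OC)c1
F4 | step 12 | ethyl 3-[(2S,4S)-2-Ar*-4-hydroxy-8-methoxychroman-6-yl]propanoate | CCOC(=O)CCc1cc(OC)c2O[C@@H](C[C@H](O)c2c1)c1cc(OC)c(O[C@@H](CO[Si](C(C)C)(C(C)C)C(C)C)[C@H](O[Si](C)(C)C(C)(C)C)c2ccc(O[Si](C(C)C)(C(C)C)C(C)C)c(OC)c2)c(OC)c1
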